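Numbering of each half: ring B = C1 (CH–CH3), C2, C3, C4 (CH–iPr). The fusion atoms are C4a and C8a. Ring A = C5 (H), C6 (CH3), C7 (OH), C8 (biaryl carbon). The retrosynthesis cuts C8–C8' first, then C7–O. It then returns ring A and C1 to the hexahydronaphthalene level and finally cuts C4–C4a and C4a–C8a together.
Enabling feature: the fifteen carbons of one half are a single head-to-tail farnesyl chain folded as a cadinane. C4a = farnesyl C1, C5–C8 = C2–C5, C8a = C6, C1–C4 = C7–C10, and the isopropyl CH = C11. The methyl branches sit where farnesyl carries them, so two new bonds to farnesyl C1 close rings A and B.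
Forward order: farnesol → diphosphate → enzymatic bicyclisation (a ten-membered ring forms first and is then split into rings A and B) → aromatisation of ring A → saturation of C1=C2 → oxygenation at C7 → dimerisation at C8.
Stereochemistry: C4 (S) comes from the cyclase. C1 (S) comes from hydrogenation on the face opposite the C4 isopropyl group. The enzyme-made C4a centre is lost on aromatisation, and one enantiopure monomer supplies both halves.

Key step: step 3

Assumption 1: the structure fixes four stereocentres but gives no descriptor for the C8–C8' axis, which carries four ortho substituents. The axis is therefore treated as undefined, and the atropisomers that the coupling may give (separable diastereomers) both count as the target.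
Assumption 2: the cyclase is a catalyst obtained by routine expression of a synthetic gene in E. coli and supplies no atoms.

Step 1
Reactants: 1 (2E,6E)-farnesol
Product: 2 (2E,6E)-farnesyl chloride
Conditions: NCS, Me2S, CH2Cl2, −40 → 0 °C
Reagents that add atoms: N-chlorosuccinimide, O=C1CCC(=O)N1Cl
Why: Corey–Kim-type chlorination activates the alcohol on sulfur and lets chloride displace it in an SN2 sense at the primary allylic carbon under nearly neutral conditions, so neither allylic transposition nor erosion of the 2E geometry is expected.

Step 2
Reactants: 2 (2E,6E)-farnesyl chloride; 3 tris(tetrabutylammonium) hydrogen diphosphate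
Product: 5 (2E,6E)-farnesyl diphosphate tris-ammonium salt, via bis(tetrabutylammonium) farnesyl diphosphate 4 (not isolated)
Conditions: 3 (2 equiv), MeCN, rt; then Dowex 50WX8 (NH4+ form), aq NH4HCO3/iPrOH; cellulose chromatography, lyophilisation
Reagents that add atoms: tris(tetrabutylammonium) hydrogen diphosphate 3, CCCC[N+](CCCC)(CCCC)CCCC.CCCC[N+](CCCC)(CCCC)CCCC.CCCC[N+](CCCC)(CCCC)CCCC.OP(=O)([O-])OP(=O)([O-])[O-]; ammonium hydrogencarbonate (counter-ions), [NH4+].OC(=O)[O-]
Why: SN2 alkylation of the poorly solvated diphosphate trianion by a primary allylic chloride in a dipolar aprotic solvent is the standard entry to allylic diphosphates; the excess of 3 suppresses double alkylation and the mildly basic exchange buffer protects the acid-labile allylic ester.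

Step 3
Reactants: 5 (2E,6E)-farnesyl diphosphate tris-ammonium salt
Product: 7 (+)-δ-cadinene, via (3R)-nerolidyl diphosphate 6 (not isolated)
Conditions: recombinant (+)-δ-cadinene synthase (Gossypium arboreum, His6-tagged, from E. coli), MgCl2 (10 mM), HEPES pH 7.5, DTT, glycerol (10% v/v), 5 fed in portions, pentane overlay, 25 °C, gentle shaking
Reagents that add atoms: none
Why: The Mg2+ cluster held by the aspartate-rich motifs ionises 5, the ion pair recombines to the tertiary allylic diphosphate 6, and rotation about its C2–C3 single bond followed by re-ionisation gives the cisoid allyl cation that the 2E alkene of 5 cannot reach directly. Farnesyl C10 attacks C1 (Markovnikov, 10-exo with respect to the C10=C11 alkene, new bond C4–C4a) to give a ten-membered cation charged at C11, a 1,3-hydride shift from C1 to C11 creates the isopropyl group and an allyl cation over C1–C3, and C6 then attacks C1 (new bond C4a–C8a) in a transannular closure that is 6-exo as seen from ring A and 6-endo as seen from ring B and leaves a tertiary cation on farnesyl C7 (target C1). Loss of the proton on farnesyl C6 gives the tetrasubstituted C1=C8a alkene of 7. This is the native reaction of a class 1 sesquiterpene cyclase and belongs to the cation–olefin polycyclisations. C4 is fixed by the face of the C10=C11 alkene that the folded chain offers to C1, and C4a by the face of the allyl cation that meets C6, both imposed by the active-site contour, and only C4 is carried to the target. The step needs 1,10-closure ahead of the competing 1,11- and early 1,6-modes, exclusion of water and one single deprotonation; the spacing of the three trisubstituted alkenes in 5 makes each closure Markovnikov and ten- or six-membered, and the closed hydrophobic pocket supplies the rest, which no simple acid achieves on a farnesyl chain.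

Step 4
Reactants: 7 (+)-δ-cadinene
Product: 9 (S)-α-calacorene, via conjugated triene 8 (not isolated)
Conditions: DDQ (2.0 equiv, added slowly as a solution), benzene, 0 °C; filtration, short basic alumina plug
Reagents that add atoms: none
Why: In this quinone dehydrogenation by hydride abstraction the doubly allylic tertiary C4a–H is by far the best hydride donor of 7, the derived pentadienyl cation loses a proton to give 8 (cross-conjugated isomers funnel the same way), the cyclohexadiene ring A of 8 is aromatised by the second equivalent, and the less hydridic C3–H of 9 should be spared while DDQ is the limiting reagent at 0 °C, so C4 stays untouched and only the C4a centre disappears.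

Step 5
Reactants: 9 (S)-α-calacorene
Product: 10 (1S,4S)-calamenene (cis)
Conditions: H2 (1 atm), 5% Pt/C, EtOAc, 0 °C → rt
Reagents that add atoms: none
Why: In this heterogeneous syn hydrogenation of a trisubstituted styrene the C4 isopropyl group stands pseudoaxial to escape the peri C5–H and screens its own face of the half-chair, so hydrogen should reach C1 and C2 from the opposite face and place the C1 methyl group cis to isopropyl, i.e. (1S); platinum is preferred to palladium because it is less prone to move the alkene towards C4.

Step 6
Reactants: 10 (1S,4S)-calamenene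
Product: 11 (1S,4S)-7-acetylcalamenene
Conditions: AcCl, AlCl3 (premixed), CH2Cl2, −20 → 0 °C; ice/aq HCl
Reagents that add atoms: acetyl chloride, CC(=O)Cl
Why: In this Friedel–Crafts acylation (Perrier mode) C7 is ortho to the C6 methyl group and para to C4a and is the only doubly activated site not flanked on both sides (C5 is wedged between C6–CH3 and the peri isopropyl group, C8 is activated by C8a alone and is peri to C1–CH3), as in the 5-selective acylation of 1,2,4-trialkylbenzenes, and the preformed acylium complex at low temperature should leave the benzylic C–H bonds alone.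

Step 7
Reactants: 11 (1S,4S)-7-acetylcalamenene
Product: 13 (1S,4S)-7-hydroxycalamenene, via aryl acetate 12 (not isolated)
Conditions: mCPBA, TFA (1 equiv), CH2Cl2, 0 °C → rt, dark; aq Na2SO3/NaHCO3 wash; then K2CO3 (cat.), degassed MeOH, rt
Reagents that add atoms: 3-chloroperoxybenzoic acid, O=C(OO)c1cccc(Cl)c1
Why: In the Baeyer–Villiger oxidation the electron-rich, ortho-substituted aryl group migrates in preference to methyl, and base-catalysed transesterification of the crude aryl acetate then frees the phenol; neither operation touches C1 or C4.

Step 8
Reactants: 13 (1S,4S)-7-hydroxycalamenene (two molecules)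
Product: 14 8,8'-bi[(1S,4S)-7-hydroxycalamenene], the target
Conditions: (tBuO)2 (0.6 equiv), PhCl, reflux, Ar; unreacted 13 recycled
Reagents that add atoms: none
Why: In this oxidative phenol coupling tert-butoxyl radicals abstract the O–H hydrogen, and because C6 (ortho) and C4a (para) of the phenoxyl radical are substituted, only dimerisation at C8 can rearomatise, which gives the ortho–ortho biphenol as known for 2,4,5-trialkylphenols and hindered terpenoid phenols; the C4–H bond lies near the arene plane (isopropyl pseudoaxial), which disfavours quinone methide formation, and one enantiopure monomer excludes heterochiral dimers.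

Compound list
1 | (2E,6E)-farnesol | CC(C)=CCC/C(C)=C/CC/C(C)=C/CO | starting material
2 | (2E,6E)-farnesyl chloride | CC(C)=CCC/C(C)=C/CC/C(C)=C/CCl | intermediate
3 | tris(tetrabutylammonium) hydrogen diphosphate | CCCC[N+](CCCC)(CCCC)CCCC.CCCC[N+](CCCC)(CCCC)CCCC.CCCC[N+](CCCC)(CCCC)CCCC.OP(=O)([O-])OP(=O)([O-])[O-] | starting material
4 | (2E,6E)-farnesyl hydrogen diphosphate, bis(tetrabutylammonium) salt | CC(C)=CCC/C(C)=C/CC/C(C)=C/COP(=O)([O-])OP(=O)(O)[O-].CCCC[N+](CCCC)(CCCC)CCCC.CCCC[N+](CCCC)(CCCC)CCCC | intermediate
5 | (2E,6E)-farnesyl diphosphate, tris-ammonium salt | CC(C)=CCC/C(C)=C/CC/C(C)=C/COP(=O)([O-])OP(=O)([O-])[O-].[NH4+].[NH4+].[NH4+] | intermediate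
6 | (3R,6E)-nerolidyl diphosphate, enzyme-bound, drawn as the tris-ammonium salt | C=C[C@@](C)(CC/C=C(\C)CCC=C(C)C)OP(=O)([O-])OP(=O)([O-])[O-].[NH4+].[NH4+].[NH4+] | intermediate
7 | (+)-δ-cadinene, (1S,8aR)-4,7-dimethyl-1-(propan-2-yl)-1,2,3,5,6,8a-hexahydronaphthalene | CC1=C[C@@H]2C(=C(C)CC[C@H]2C(C)C)CC1 | intermediate
8 | (1S)-4,7-dimethyl-1-(propan-2-yl)-1,2,5,6-tetrahydronaphthalene (C1=C2, C4a=C8a, C5=C6 triene in the numbering used here) | CC1=CC2=C(CC1)C(C)=CC[C@H]2C(C)C | intermediate
9 | (S)-α-calacorene, (1S)-4,7-dimethyl-1-(propan-2-yl)-1,2-dihydronaphthalene | Cc1cc2c(cc1)C(C)=CC[C@H]2C(C)C | intermediate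
10 | (1S,4S)-calamenene, cis, (1S,4S)-1,6-dimethyl-4-(propan-2-yl)-1,2,3,4-tetrahydronaphthalene | Cc1cc2c(cc1)[C@@H](C)CC[C@H]2C(C)C | intermediate
11 | 1-[(5S,8S)-3,8-dimethyl-5-(propan-2-yl)-5,6,7,8-tetrahydronaphthalen-2-yl]ethan-1-one | Cc1cc2c(cc1C(C)=O)[C@@H](C)CC[C@H]2C(C)C | intermediate
12 | (5S,8S)-3,8-dimethyl-5-(propan-2-yl)-5,6,7,8-tetrahydronaphthalen-2-yl acetate | Cc1cc2c(cc1OC(C)=O)[C@@H](C)CC[C@H]2C(C)C | intermediate
13 | (1S,4S)-7-hydroxycalamenene, (5S,8S)-3,8-dimethyl-5-(propan-2-yl)-5,6,7,8-tetrahydronaphthalen-2-ol | Cc1cc2c(cc1O)[C@@H](C)CC[C@H]2C(C)C | intermediate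
14 | (5S,5'S,8S,8'S)-3,3',8,8'-tetramethyl-5,5'-di(propan-2-yl)-5,5',6,6',7,7',8,8'-octahydro-[1,1'-binaphthalene]-2,2'-diol | Cc1cc2c(c(-c3c(O)c(C)cc4c3[C@@H](C)CC[C@H]4C(C)C)c1O)[C@@H](C)CC[C@H]2C(C)C | target

Total step count: 8. Longest linear sequence: 8 steps (1 → 14; the last step joins two molecules of the same monomer).

Steps most likely to fail

Step 4. A third hydride abstraction, from C3–H of 9, may compete with the first two. That would carry material to the naphthalene level with loss of the C4 stereocentre. In addition, acid-induced tautomerisation of 8 may drain material to the tetralin level without control at C1.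
The fallback fixes the oxidation level with C–O bonds and removes them without any oxidant. It sets out from 7. mCPBA (2.2 equiv, NaHCO3, CH2Cl2, 0 °C) should give the 5,6:1,8a-bis-epoxide F1. LiNEt2 (Et2O/THF, reflux) takes the least hindered syn β-protons, those of the two methyl groups, and should isomerise both oxiranes to the bis(exo-methylene) 5,8a-diol F2. Catalytic TsOH in benzene then removes two molecules of water, as in the carveol-to-cymene aromatisation, and moves the alkenes into conjugation. This returns to the route at 9. F2 less two waters is C15H20, so the naphthalene level cannot be reached.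

Step 8. Carbon–carbon bond formation at the crowded C8 may be slow. Carbon–oxygen coupling, loss of C4–H towards a quinone methide, or further oxidation of the biphenol could then take over.
The fallback replaces the oxidative coupling by a reductive aryl–aryl coupling. It sets out from 13.
- NIS with catalytic TsOH in MeCN should iodinate C8, the only free position ortho or para to the hydroxyl group, to give 8-iodo-7-hydroxycalamenene F3.
- MeI and K2CO3 in acetone give the methyl ether F4.
- Ullmann coupling with activated Cu bronze (neat or in DMF, about 200 °C) gives the biaryl dimethyl ether F5.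
- BBr3 (CH2Cl2, −78 → 0 °C) cleaves both ethers and comes back to the route at 14.

Step 5. Facial selectivity on the metal surface may be poor, or the alkene may migrate towards C4 before reduction.
The fallback replaces substrate control by catalyst control. It sets out from 9. Homogeneous asymmetric hydrogenation with a cationic iridium P,N complex, [Ir(cod)(tBu-PHOX)][B(3,5-(CF3)2C6H3)4], H2 (50 bar), CH2Cl2, rt, is a catalyst class proven on 1-methyl-3,4-dihydronaphthalenes. The ligand enantiomer that reinforces the substrate bias is identified in a two-run comparison. The sequence comes back to the route at 10 and makes no new compound (F0).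

Further compounds
F1 | step 4 | (4S,4aR)-δ-cadinene 5,6:1,8a-bis-epoxide (epoxide carbons undefined) | CC12OC1[C@@H]1C3(OC3(C)CC[C@H]1C(C)C)CC2
F2 | step 4 | 1,6-bis(methylidene)cadinane-5,8a-diol (carbinol centres undefined) | C=C1C(O)[C@@H]2C(O)(C(=C)CC[C@H]2C(C)C)CC1
F3 | step 8 | (1S,4S)-8-iodo-7-hydroxycalamenene | Cc1cc2c(c(I)c1O)[C@@H](C)CC[C@H]2C(C)C
F4 | step 8 | (1S,4S)-8-iodo-7-methoxycalamenene | COc1c(C)cc2c(c1I)[C@@H](C)CC[C@H]2C(C)C
F5 | step 8 | 8,8'-bi[(1S,4S)-7-methoxycalamenene] | COc1c(C)cc2c(c1-c1c(OC)c(C)cc3c1[C@@H](C)CC[C@H]3C(C)C)[C@@H](C)CC[C@H]2C(C)C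
F0 | step 5 | none | none
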